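## Retrosynthetic overview
1. C3–C4: the (E)-2-alkylbut-2-ene-1,4-diyl diacetate terminus is made in one flask from symmetric but-2-yne-1,4-diol. A C16 homoallylic Grignard reagent adds by anti-carbomagnesiation, and the product is acetylated in situ.
2. C5–C6 and C7–CH3: the (E)-trisubstituted alkene and the C4–C5 spacer come from a terminal alkyne by syn-methylalumination and opening of oxirane.
3. C9–C1′: the only stereocentre comes from an anti-SN2′ substitution of an (S)-allylic picolinate by a silylbutynyl cuprate. The carbinol is set by CBS reduction, and picolinic acid supplies the chelating leaving group.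
4. Rings: the single carbocycle is bought as 2,4,4-trimethylcyclohexenone. No ring is formed; the allylic transposition moves its double bond into the final position.
5. Numbering: C1 = CH2OAc on the =CH, C2=C3, C20 = CH2OAc on C3, C4–C5, C6=C7(CH3), C8–C9, ring stereocentre C1′.

Assumption: 1 (CAS 13395-71-6) is taken as a catalogue compound; if out of stock it is one step from isobutyraldehyde and ethyl vinyl ketone (acid-catalysed Robinson annulation).

## Route

Step 1
Reactants: 1 2,4,4-trimethylcyclohex-2-en-1-one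
Product: 2 (1S)-2,4,4-trimethylcyclohex-2-en-1-ol
Conditions: (R)-Me-CBS (10 mol %), BH3·SMe2 (0.7 equiv), THF, −20 °C; MeOH quench
Reagents that add atoms: none
Why: Corey–Bakshi–Shibata reduction, in which the α-methylated alkenyl arm acts as the large substituent, so the (R)-oxazaborolidine·BH3 complex delivers hydride to one carbonyl face and gives the (S)-allylic alcohol by clean 1,2-reduction while the hindered trisubstituted alkene is not hydroborated.

Step 2
Reactants: 2 (1S)-2,4,4-trimethylcyclohex-2-en-1-ol; 3 pyridine-2-carboxylic acid (picolinic acid)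
Product: 4 (1S)-2,4,4-trimethylcyclohex-2-en-1-yl pyridine-2-carboxylate
Conditions: DCC, DMAP (cat.), CH2Cl2, 0 °C → rt
Reagents that add atoms: none
Why: Steglich esterification at oxygen leaves the C–O stereocentre untouched and installs a leaving group whose pyridine nitrogen and carbonyl oxygen can chelate magnesium in the next step.

Step 3
Reactants: 4 (1S)-2,4,4-trimethylcyclohex-2-en-1-yl pyridine-2-carboxylate; 5 (4-bromobut-1-yn-1-yl)trimethylsilane
Product: 8 trimethyl{4-[(1S)-2,6,6-trimethylcyclohex-2-en-1-yl]but-1-yn-1-yl}silane, via Grignard reagent 6 (not isolated), via homocuprate 7 (not isolated)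
Conditions: 5 (3 equiv), Mg, THF, rt → 40 °C; CuBr·SMe2 (1.5 equiv), THF, −40 °C; then 4, −40 → 0 °C; aq NH4Cl/NH3
Reagents that add atoms: none
Why: Copper-mediated anti-SN2′ allylic substitution, in which the MgBr2-chelated picolinate leaves easily and the cuprate attacks the γ-carbon next to the gem-dimethyl group on the face opposite the pseudoaxial C–O bond, so the carbinol chirality is relayed 1,3 into the (S)-configured ring stereocentre and the double bond moves to its final 2,3-position.

Step 4
Reactants: 8 trimethyl{4-[(1S)-2,6,6-trimethylcyclohex-2-en-1-yl]but-1-yn-1-yl}silane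
Product: 9 (6S)-6-(but-3-yn-1-yl)-1,5,5-trimethylcyclohex-1-ene
Conditions: K2CO3 (cat.), MeOH, rt
Reagents that add atoms: none
Why: Methoxide-induced protodesilylation cleaves only the C(sp)–Si bond and touches neither the ring alkene nor the non-acidic allylic stereocentre.

Step 5
Reactants: 9 (6S)-6-(but-3-yn-1-yl)-1,5,5-trimethylcyclohex-1-ene; 10 oxirane
Product: 13 (3E)-4-methyl-6-[(1S)-2,6,6-trimethylcyclohex-2-en-1-yl]hex-3-en-1-ol, via alkenylalane 11 (not isolated), via lithium alanate 12 (not isolated)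
Conditions: Me3Al (2 equiv), Cp2ZrCl2 (25 mol %), CH2Cl2, rt; evaporate, hexane; n-BuLi, THF, −30 °C; 10 (3 equiv), −30 °C → rt; 1 M HCl
Reagents that add atoms: trimethylaluminium, C[Al](C)C
Why: Negishi zirconium-catalysed methylalumination adds CH3 and Al syn with Al on the terminal carbon, and the derived ate complex opens oxirane with retention at the sp2 carbon, which fixes the (E)-C6=C7 alkene and adds C4–C5 in the same flask.

Step 6
Reactants: 13 (3E)-4-methyl-6-[(1S)-2,6,6-trimethylcyclohex-2-en-1-yl]hex-3-en-1-ol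
Product: 14 (6S)-6-[(3E)-6-bromo-3-methylhex-3-en-1-yl]-1,5,5-trimethylcyclohex-1-ene
Conditions: CBr4, PPh3, CH2Cl2, 0 °C
Reagents that add atoms: carbon tetrabromide, BrC(Br)(Br)Br
Why: The Appel reaction converts the unhindered primary alcohol by SN2 under neutral conditions that leave both trisubstituted alkenes and the stereocentre alone.

Step 7
Reactants: 14 (6S)-6-[(3E)-6-bromo-3-methylhex-3-en-1-yl]-1,5,5-trimethylcyclohex-1-ene; 15 but-2-yne-1,4-diol
Product: 20 (2E)-2-{(3E)-4-methyl-6-[(1S)-2,6,6-trimethylcyclohex-2-en-1-yl]hex-3-en-1-yl}but-2-ene-1,4-diyl diacetate, via Grignard reagent 16 (not isolated), via butynediol dialkoxide 17 (not isolated), via alkenylmagnesium chelate 18 (not isolated), via enediol 19 (not isolated)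
Conditions: 14, Mg, THF, 40 °C; separately 15 (1.5 equiv), MeMgBr (3.0 equiv), THF, 0 °C; combine, CuI (15 mol %), THF–Et2O, 0 → 40 °C, 16 h; AcOH, 0 °C; then Ac2O, pyridine, DMAP (cat.), rt
Reagents that add atoms: acetic anhydride, CC(=O)OC(C)=O
Why: Copper-catalysed anti-carbomagnesiation of a propargylic alkoxide, in which the symmetry of the diol makes both alkyne carbons equivalent (no regiochemical issue), the alkyl group adds trans to magnesium, magnesium ends cis to and chelated by the geminal CH2O arm, protonolysis therefore gives only the enediol with the two CH2O groups trans (chain cis to C1), the dialkoxide form suppresses β-elimination to an allenol, and the two primary allylic alcohols are acetylated in the same flask.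

## Compound list
1 | 2,4,4-trimethylcyclohex-2-en-1-one | CC1=CC(C)(C)CCC1=O | starting material
2 | (1S)-2,4,4-trimethylcyclohex-2-en-1-ol | CC1=CC(C)(C)CC[C@@H]1O | intermediate
3 | pyridine-2-carboxylic acid (picolinic acid) | OC(=O)c1ccccn1 | starting material
4 | (1S)-2,4,4-trimethylcyclohex-2-en-1-yl pyridine-2-carboxylate | CC1=CC(C)(C)CC[C@@H]1OC(=O)c1ccccn1 | intermediate
5 | (4-bromobut-1-yn-1-yl)trimethylsilane | C[Si](C)(C)C#CCCBr | starting material
6 | [4-(trimethylsilyl)but-3-yn-1-yl]magnesium bromide | C[Si](C)(C)C#CCC[Mg]Br | intermediate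
7 | bromomagnesium bis[4-(trimethylsilyl)but-3-yn-1-yl]cuprate | C[Si](C)(C)C#CCC[Cu-]CCC#C[Si](C)(C)C.[Mg+]Br | intermediate
8 | trimethyl{4-[(1S)-2,6,6-trimethylcyclohex-2-en-1-yl]but-1-yn-1-yl}silane | C[Si](C)(C)C#CCC[C@@H]1C(C)=CCCC1(C)C | intermediate
9 | (6S)-6-(but-3-yn-1-yl)-1,5,5-trimethylcyclohex-1-ene | C#CCC[C@@H]1C(C)=CCCC1(C)C | intermediate
10 | oxirane | C1CO1 | starting material
11 | dimethyl{(1E)-2-methyl-4-[(1S)-2,6,6-trimethylcyclohex-2-en-1-yl]but-1-en-1-yl}alane | C[Al](C)/C=C(\C)CC[C@@H]1C(C)=CCCC1(C)C | intermediate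
12 | lithium butyl(dimethyl){(1E)-2-methyl-4-[(1S)-2,6,6-trimethylcyclohex-2-en-1-yl]but-1-en-1-yl}alanate | [Li+].CCCC[Al-](C)(C)/C=C(\C)CC[C@@H]1C(C)=CCCC1(C)C | intermediate
13 | (3E)-4-methyl-6-[(1S)-2,6,6-trimethylcyclohex-2-en-1-yl]hex-3-en-1-ol | OCC/C=C(\C)CC[C@@H]1C(C)=CCCC1(C)C | intermediate
14 | (6S)-6-[(3E)-6-bromo-3-methylhex-3-en-1-yl]-1,5,5-trimethylcyclohex-1-ene | BrCC/C=C(\C)CC[C@@H]1C(C)=CCCC1(C)C | intermediate
15 | but-2-yne-1,4-diol | OCC#CCO | starting material
16 | {(3E)-4-methyl-6-[(1S)-2,6,6-trimethylcyclohex-2-en-1-yl]hex-3-en-1-yl}magnesium bromide | Br[Mg]CC/C=C(\C)CC[C@@H]1C(C)=CCCC1(C)C | intermediate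
17 | but-2-yne-1,4-diol bis(bromomagnesium) alkoxide | Br[Mg]OCC#CCO[Mg]Br | intermediate
18 | C2-magnesiated enediol bis(bromomagnesium) alkoxide (Mg on C2 cis to C20H2O, chain on C3 cis to C1) | Br[Mg]OC/C([Mg]Br)=C(\CC/C=C(\C)CC[C@@H]1C(C)=CCCC1(C)C)CO[Mg]Br | intermediate
19 | (2E)-2-{(3E)-4-methyl-6-[(1S)-2,6,6-trimethylcyclohex-2-en-1-yl]hex-3-en-1-yl}but-2-ene-1,4-diol | OC/C=C(\CC/C=C(\C)CC[C@@H]1C(C)=CCCC1(C)C)CO | intermediate
20 | (2E)-2-{(3E)-4-methyl-6-[(1S)-2,6,6-trimethylcyclohex-2-en-1-yl]hex-3-en-1-yl}but-2-ene-1,4-diyl diacetate (CNP0186001.1) | CC(=O)OC/C=C(\CC/C=C(\C)CC[C@@H]1C(C)=CCCC1(C)C)COC(C)=O | target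

## Step count and risks
Total step count: 7. Longest linear sequence: 7 (1 → 2 → 4 → 8 → 9 → 13 → 14 → 20).

**Step 7 is the most likely to fail.** Only about one equivalent of a valuable sp3 Grignard reagent meets an internal alkyne held in a poorly soluble dialkoxide. Protonation, homocoupling or low conversion can therefore dominate.

The fallback gives up carbometalation and forms C3–C4 by cross-coupling. It sets out from 14 and 15 and comes back at 20.
- 15 is trans-hydroaluminated with Red-Al and iodinated to (2Z)-2-iodobut-2-ene-1,4-diol F1.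
- F1 is acetylated to (2Z)-2-iodobut-2-ene-1,4-diyl diacetate F2.
- 14 is turned with Zn dust/LiCl into the homoallylic zinc bromide F3.
- Negishi coupling of F3 with F2 (PdCl2(dppf), THF, rt) replaces iodine with retention and gives 20 directly.

**Step 3 is second.** The γ-carbon is neopentyl, so direct α-attack, elimination to the diene, or erosion of chirality transfer through a π-allyl species may compete.

The fallback makes the C1′–C9 bond by a suprafacial sigmatropic shift instead of a substitution. It sets out from 1 and comes back at 8.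
- 1 is reduced with the (S)-CBS catalyst to (1R)-2,4,4-trimethylcyclohex-2-en-1-ol F4.
- Johnson–Claisen rearrangement (triethyl orthoacetate, cat. propionic acid, 140 °C) gives ethyl [(1S)-2,6,6-trimethylcyclohex-2-en-1-yl]acetate F5.
- LiAlH4 gives 2-[(1S)-2,6,6-trimethylcyclohex-2-en-1-yl]ethanol F6.
- I2/PPh3/imidazole gives (6S)-6-(2-iodoethyl)-1,5,5-trimethylcyclohex-1-ene F7.
- Lithium (trimethylsilyl)acetylide in THF/DMPU alkylates F7 to 8.

**Step 5 is third.** The methylalumination itself is reliable. Opening of oxirane by the alanate can suffer from competing methyl or butyl transfer and from residual Me3Al.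

The fallback avoids the epoxide, the bromide and the Grignard reagent altogether. It sets out from 9 and comes back at 19.
- 9 is methylaluminated to 11 as before and coupled in the same flask with vinyl bromide (Pd(PPh3)4, ZnCl2). This gives (6S)-1,5,5-trimethyl-6-[(3E)-3-methylhexa-3,5-dien-1-yl]cyclohex-1-ene F8.
- 9-BBN adds selectively to the terminal vinyl group to give the B-homoallyl-9-borabicyclononane F9.
- B-alkyl Suzuki coupling of F9 with the iododiol F1 (PdCl2(dppf), Cs2CO3, DMF/H2O) gives 19.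
- 19 is acetylated as in the last stage of step 7.

## Further compounds
F1 | step 7 | (2Z)-2-iodobut-2-ene-1,4-diol | OC/C=C(\I)CO
F2 | step 7 | (2Z)-2-iodobut-2-ene-1,4-diyl diacetate | CC(=O)OC/C=C(\I)COC(C)=O
F3 | step 7 | {(3E)-4-methyl-6-[(1S)-2,6,6-trimethylcyclohex-2-en-1-yl]hex-3-en-1-yl}zinc bromide | Br[Zn]CC/C=C(\C)CC[C@@H]1C(C)=CCCC1(C)C
F4 | step 3 | (1R)-2,4,4-trimethylcyclohex-2-en-1-ol | CC1=CC(C)(C)CC[C@H]1O
F5 | step 3 | ethyl [(1S)-2,6,6-trimethylcyclohex-2-en-1-yl]acetate | CCOC(=O)C[C@@H]1C(C)=CCCC1(C)C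
F6 | step 3 | 2-[(1S)-2,6,6-trimethylcyclohex-2-en-1-yl]ethanol | OCC[C@@H]1C(C)=CCCC1(C)C
F7 | step 3 | (6S)-6-(2-iodoethyl)-1,5,5-trimethylcyclohex-1-ene | ICC[C@@H]1C(C)=CCCC1(C)C
F8 | step 5 | (6S)-1,5,5-trimethyl-6-[(3E)-3-methylhexa-3,5-dien-1-yl]cyclohex-1-ene | C=C/C=C(\C)CC[C@@H]1C(C)=CCCC1(C)C
F9 | step 5 | 9-{(3E)-4-methyl-6-[(1S)-2,6,6-trimethylcyclohex-2-en-1-yl]hex-3-en-1-yl}-9-borabicyclo[3.3.1]nonane | C(C/C=C(\C)CC[C@@H]1C(C)=CCCC1(C)C)B1C2CCCC1CCC2
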